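The aryl–acyl bond C4–C4a of ring C is made last, by an aryne annulation. Fluoride releases a 3,5-bis(methoxymethoxy)-4-prenylbenzyne. The oxygen at C5 of ring A, flanking C4a, polarises the triple bond, so the alkoxide of an enantiopure (S)-3-aryl-3-hydroxy Weinreb amide adds at C8a. The aryl anion thus placed at C4a acylates itself on the tethered amide. One operation joins both halves, forms O1–C8a and closes ring C through C4–C4a without touching C2. Because the prenyl group at C6 lies para to C8a on a locally symmetric ring A, no 6-/8-prenyl ambiguity arises. The precursor is an open-chain hydroxy amide bearing the finished dienylchroman.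

Key step: step 10

Assumption: flavanone numbering is used (ring C: O1, C2, C3, C4; ring A: C4a to C8a); (E)-β-ocimene is taken as purchasable isomerically pure; the sense of induction in steps 3 and 4 is assigned by analogy with related substrates, and the antipodal ligand is used if a model shows the opposite sense.

Step 1
Reactants: 1 3-bromo-4,5-dihydroxybenzaldehyde
Product: 2 3-bromo-4-hydroxy-5-(methoxymethoxy)benzaldehyde
Conditions: NaH (2.1 equiv), DMSO/THF, rt; MOMCl (1.0 equiv), rt; aq. NH4Cl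
Reagents that add atoms: chloromethyl methyl ether, COCCl
Why: With two equivalents of NaH the catechol dianion should be alkylated (Williamson-type) at the more basic, unhindered C5 phenoxide meta to the formyl group and not at the delocalised, bromine-flanked C4 phenoxide.

Step 2
Reactants: 2 3-bromo-4-hydroxy-5-(methoxymethoxy)benzaldehyde; 3 (E)-β-ocimene [(3E)-3,7-dimethylocta-1,3,6-triene]
Product: 5 3-[(3E)-3,7-dimethylocta-3,6-dien-1-yl]-4-hydroxy-5-(methoxymethoxy)benzaldehyde, via B-alkylborane 4 (not isolated)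
Conditions: 3 (1.5 equiv), 9-BBN (1.4 equiv), THF, 0 °C to rt; then 2, Pd(OAc)2 (5 mol %), SPhos (10 mol %), aq. K3PO4 (4 equiv), THF, 60 °C
Reagents that add atoms: none
Why: 9-BBN should hydroborate only the monosubstituted vinyl terminus of the triene (anti-Markovnikov), and the primary alkylborane then undergoes B-alkyl Suzuki–Miyaura coupling with the aryl bromide with the (E)-trisubstituted alkene retained.

Step 3
Reactants: 5 3-[(3E)-3,7-dimethylocta-3,6-dien-1-yl]-4-hydroxy-5-(methoxymethoxy)benzaldehyde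
Product: 6 (2S)-8-(methoxymethoxy)-2-methyl-2-[(1E)-4-methylpenta-1,3-dien-1-yl]-3,4-dihydro-2H-chromene-6-carbaldehyde
Conditions: Pd(OCOCF3)2 (10 mol %), (S,S)-Bn-BOXAX [2,2′-bis(4-benzyl-4,5-dihydrooxazol-2-yl)-1,1′-binaphthyl] (20 mol %), p-benzoquinone (4 equiv), MeOH, 60 °C
Reagents that add atoms: none
Why: In this enantioselective Wacker-type oxidative cyclisation the phenol should add 6-exo to the palladium-activated trisubstituted alkene on the face dictated by the ligand, setting the (S) quaternary centre, and β-hydride elimination into the only adjacent CH2 gives the (E)-diene while benzoquinone returns zerovalent to divalent palladium.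

Step 4
Reactants: 6 (2S)-8-(methoxymethoxy)-2-methyl-2-[(1E)-4-methylpenta-1,3-dien-1-yl]-3,4-dihydro-2H-chromene-6-carbaldehyde
Product: 8 methyl (3S)-3-hydroxy-3-[(2S)-8-(methoxymethoxy)-2-methyl-2-[(1E)-4-methylpenta-1,3-dien-1-yl]-3,4-dihydro-2H-chromen-6-yl]propanoate, via silyl ether 7 (not isolated)
Conditions: Ti(OiPr)4 (5 mol %), (S)-2-amino-2′-hydroxy-1,1′-binaphthyl-derived tridentate Schiff-base ligand, 3,5-di-tert-butylsalicylic acid, 1-methoxy-1-(trimethylsilyloxy)ethene (1.5 equiv), Et2O, −10 °C; then K2CO3 (0.2 equiv), MeOH, 0 °C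
Reagents that add atoms: 1-methoxy-1-(trimethylsilyloxy)ethene, C=C(OC)O[Si](C)(C)C
Why: In this catalytic asymmetric Mukaiyama aldol addition the chiral tetravalent titanium complex should expose the Si face of the aldehyde to the ketene acetal, setting the (S) carbinol centre independently of the remote quaternary centre, and mild methanolysis then removes the transferred silyl group.

Step 5
Reactants: 8 methyl (3S)-3-hydroxy-3-[(2S)-8-(methoxymethoxy)-2-methyl-2-[(1E)-4-methylpenta-1,3-dien-1-yl]-3,4-dihydro-2H-chromen-6-yl]propanoate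
Product: 9 (3S)-3-hydroxy-N-methoxy-N-methyl-3-[(2S)-8-(methoxymethoxy)-2-methyl-2-[(1E)-4-methylpenta-1,3-dien-1-yl]-3,4-dihydro-2H-chromen-6-yl]propanamide
Conditions: MeNHOMe·HCl (3 equiv), i-PrMgCl (7 equiv), THF, −20 to 0 °C
Reagents that add atoms: N,O-dimethylhydroxylamine hydrochloride, CNOC.Cl
Why: Weinreb amidation with the chloromagnesium amide of N,O-dimethylhydroxylamine should convert the ester into the amide with the β-hydroxy group carried as its magnesium alkoxide and the carbinol centre untouched.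

Step 6
Reactants: 10 1,3-bis(methoxymethoxy)benzene
Product: 12 1,3-bis(methoxymethoxy)-2-(3-methylbut-2-en-1-yl)benzene, via aryllithium 11 (not isolated)
Conditions: n-BuLi (1.1 equiv), THF, 0 °C; CuI (10 mol %), prenyl bromide (1.2 equiv), −78 °C to rt
Reagents that add atoms: 1-bromo-3-methylbut-2-ene, CC(C)=CCBr
Why: Directed ortho-metalation should occur at the position flanked by both methoxymethoxy groups, and the aryllithium is then alkylated by prenyl bromide with copper assistance.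

Step 7
Reactants: 12 1,3-bis(methoxymethoxy)-2-(3-methylbut-2-en-1-yl)benzene
Product: 14 3,5-bis(methoxymethoxy)-4-(3-methylbut-2-en-1-yl)phenol, via arylboronate 13 (not isolated)
Conditions: [Ir(OMe)(cod)]2 (1.5 mol %), 4,4′-di-tert-butyl-2,2′-bipyridine (3 mol %), B2pin2 (1.0 equiv), THF, 70 °C; then 30 % H2O2, aq. NaOH, THF, 0 °C
Reagents that add atoms: hydrogen peroxide, OO
Why: Sterically governed iridium-catalysed C–H borylation should occur only at the single ring position without an ortho substituent (para to the prenyl group), and oxidation of the boronate gives the phenol whose oxygen becomes O1.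

Step 8
Reactants: 14 3,5-bis(methoxymethoxy)-4-(3-methylbut-2-en-1-yl)phenol
Product: 15 2-bromo-3,5-bis(methoxymethoxy)-4-(3-methylbut-2-en-1-yl)phenol
Conditions: NBS (1.0 equiv), CH2Cl2, −78 °C
Reagents that add atoms: N-bromosuccinimide, O=C1CCC(=O)N1Br
Why: Electrophilic aromatic bromination of the highly activated phenol should occur ortho to the hydroxy group (para is blocked), and since the two ortho positions are equivalent by symmetry one equivalent gives a single monobromide before the prenyl alkene reacts.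

Step 9
Reactants: 15 2-bromo-3,5-bis(methoxymethoxy)-4-(3-methylbut-2-en-1-yl)phenol
Product: 18 3,5-bis(methoxymethoxy)-4-(3-methylbut-2-en-1-yl)-2-(trimethylsilyl)phenyl trifluoromethanesulfonate, via aryl silyl ether 16 (not isolated), via lithium silylphenolate 17 (not isolated)
Conditions: HMDS, THF, 65 °C, then evaporation; n-BuLi (1.1 equiv), THF, −78 °C; PhNTf2 (1.2 equiv), −78 °C to rt
Reagents that add atoms: hexamethyldisilazane, C[Si](C)(C)N[Si](C)(C)C; N-phenylbis(trifluoromethanesulfonimide), O=S(=O)(N(c1ccccc1)S(=O)(=O)C(F)(F)F)C(F)(F)F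
Why: O-Silylation, bromine–lithium exchange and anionic 1,3 O-to-C silyl migration (retro-Brook rearrangement) should place the trimethylsilyl group ortho to the phenoxide, which is then triflated to the silylaryl triflate aryne precursor.

Step 10
Reactants: 9 (3S)-3-hydroxy-N-methoxy-N-methyl-3-[(2S)-8-(methoxymethoxy)-2-methyl-2-[(1E)-4-methylpenta-1,3-dien-1-yl]-3,4-dihydro-2H-chromen-6-yl]propanamide; 18 3,5-bis(methoxymethoxy)-4-(3-methylbut-2-en-1-yl)-2-(trimethylsilyl)phenyl trifluoromethanesulfonate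
Product: 22 (2S)-5,7-bis(methoxymethoxy)-2-[(2S)-8-(methoxymethoxy)-2-methyl-2-[(1E)-4-methylpenta-1,3-dien-1-yl]-3,4-dihydro-2H-chromen-6-yl]-6-(3-methylbut-2-en-1-yl)-2,3-dihydro-4H-chromen-4-one, via sodium alkoxide 19 (not isolated), via aryne 20 (not isolated), via hemiaminal alkoxide 21 (not isolated)
Conditions: NaH (1.05 equiv), THF, 0 °C; then 18 (1.5 equiv), KF (4 equiv), 18-crown-6 (4 equiv), THF, 0 °C to rt; sat. aq. NH4Cl
Reagents that add atoms: none
Why: Proposed new method: fluoride unmasks aryne 20 from 18, the proton-free alkoxide 19 adds its oxygen to the aryne carbon remote from the flanking methoxymethoxy group (the future C8a), and the aryl anion left at the future C4a attacks the N-methoxy-N-methylamide carbonyl to give hemiaminal alkoxide 21, which releases the ketone on work-up. The closest known reaction type is the fluoride-induced annulation of 2-(trimethylsilyl)aryl triflates with salicylate esters to xanthones (phenoxide addition, then aryl-anion acylation); here an aliphatic benzylic alkoxide and an enolisable amide take those roles. Ring C closes by a 6-exo-trig attack of C4a on C4. No new stereocentre is formed in the product: the carbinol C–O bond is never broken, so C2 keeps the (S) configuration from step 4, and the tetrahedral intermediate shields C3 from enolisation and retro-oxa-Michael opening until neutral work-up. The step needs regioselective O-addition, secured by the inductive polarisation of the aryne by the C5 oxygen as in 3-alkoxybenzynes, and acylation faster than protonation or α-deprotonation of the aryl anion, secured by the aprotic alkoxide, THF and the six-membered geometry; the prenyl position is fixed by the symmetry of phenol 14.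

Step 11
Reactants: 22 (2S)-5,7-bis(methoxymethoxy)-2-[(2S)-8-(methoxymethoxy)-2-methyl-2-[(1E)-4-methylpenta-1,3-dien-1-yl]-3,4-dihydro-2H-chromen-6-yl]-6-(3-methylbut-2-en-1-yl)-2,3-dihydro-4H-chromen-4-one
Product: 24 (2S)-5,7-dihydroxy-2-[(2S)-8-hydroxy-2-methyl-2-[(1E)-4-methylpenta-1,3-dien-1-yl]-3,4-dihydro-2H-chromen-6-yl]-6-(3-methylbut-2-en-1-yl)-2,3-dihydro-4H-chromen-4-one, via tris(trimethylsilyl) ether 23 (not isolated)
Conditions: TMSOTf (9 equiv), 2,2′-bipyridyl (13 equiv), MeCN, 0 °C to rt; then H2O, rt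
Reagents that add atoms: none
Why: The trimethylsilyl triflate–2,2′-bipyridyl complex should convert aryl methoxymethyl ethers into aryl silyl ethers under essentially non-acidic conditions (the acetal carbon leaving as an N-methoxymethylpyridinium salt) and water then hydrolyses the silyl ethers, leaving the tertiary dienyl ether, the prenyl group and both stereocentres untouched.

Compound list
1 | 3-bromo-4,5-dihydroxybenzaldehyde | O=Cc1cc(O)c(O)c(Br)c1 | starting material
2 | 3-bromo-4-hydroxy-5-(methoxymethoxy)benzaldehyde | O=Cc1cc(OCOC)c(O)c(Br)c1 | intermediate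
3 | (E)-β-ocimene, (3E)-3,7-dimethylocta-1,3,6-triene | C=C/C(C)=C/CC=C(C)C | starting material
4 | 9-[(3E)-3,7-dimethylocta-3,6-dien-1-yl]-9-borabicyclo[3.3.1]nonane | B1(CC/C(C)=C/CC=C(C)C)C2CCCC1CCC2 | intermediate
5 | 3-[(3E)-3,7-dimethylocta-3,6-dien-1-yl]-4-hydroxy-5-(methoxymethoxy)benzaldehyde | O=Cc1cc(OCOC)c(O)c(CC/C(C)=C/CC=C(C)C)c1 | intermediate
6 | (2S)-8-(methoxymethoxy)-2-methyl-2-[(1E)-4-methylpenta-1,3-dien-1-yl]-3,4-dihydro-2H-chromene-6-carbaldehyde | CC(C)=C/C=C/[C@]1(C)CCc2cc(C=O)cc(OCOC)c2O1 | intermediate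
7 | methyl (3S)-3-[(2S)-8-(methoxymethoxy)-2-methyl-2-[(1E)-4-methylpenta-1,3-dien-1-yl]-3,4-dihydro-2H-chromen-6-yl]-3-(trimethylsilyloxy)propanoate | CC(C)=C/C=C/[C@]1(C)CCc2cc([C@@H](O[Si](C)(C)C)CC(=O)OC)cc(OCOC)c2O1 | intermediate
8 | methyl (3S)-3-hydroxy-3-[(2S)-8-(methoxymethoxy)-2-methyl-2-[(1E)-4-methylpenta-1,3-dien-1-yl]-3,4-dihydro-2H-chromen-6-yl]propanoate | CC(C)=C/C=C/[C@]1(C)CCc2cc([C@@H](O)CC(=O)OC)cc(OCOC)c2O1 | intermediate
9 | (3S)-3-hydroxy-N-methoxy-N-methyl-3-[(2S)-8-(methoxymethoxy)-2-methyl-2-[(1E)-4-methylpenta-1,3-dien-1-yl]-3,4-dihydro-2H-chromen-6-yl]propanamide | CC(C)=C/C=C/[C@]1(C)CCc2cc([C@@H](O)CC(=O)N(C)OC)cc(OCOC)c2O1 | intermediate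
10 | 1,3-bis(methoxymethoxy)benzene | COCOc1cccc(OCOC)c1 | starting material
11 | [2,6-bis(methoxymethoxy)phenyl]lithium | [Li]c1c(OCOC)cccc1OCOC | intermediate
12 | 1,3-bis(methoxymethoxy)-2-(3-methylbut-2-en-1-yl)benzene | CC(C)=CCc1c(OCOC)cccc1OCOC | intermediate
13 | 2-[3,5-bis(methoxymethoxy)-4-(3-methylbut-2-en-1-yl)phenyl]-4,4,5,5-tetramethyl-1,3,2-dioxaborolane | CC(C)=CCc1c(OCOC)cc(B2OC(C)(C)C(C)(C)O2)cc1OCOC | intermediate
14 | 3,5-bis(methoxymethoxy)-4-(3-methylbut-2-en-1-yl)phenol | CC(C)=CCc1c(OCOC)cc(O)cc1OCOC | intermediate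
15 | 2-bromo-3,5-bis(methoxymethoxy)-4-(3-methylbut-2-en-1-yl)phenol | CC(C)=CCc1c(OCOC)cc(O)c(Br)c1OCOC | intermediate
16 | [2-bromo-3,5-bis(methoxymethoxy)-4-(3-methylbut-2-en-1-yl)phenoxy]trimethylsilane | CC(C)=CCc1c(OCOC)cc(O[Si](C)(C)C)c(Br)c1OCOC | intermediate
17 | lithium 3,5-bis(methoxymethoxy)-4-(3-methylbut-2-en-1-yl)-2-(trimethylsilyl)phenolate | CC(C)=CCc1c(OCOC)cc([O-])c([Si](C)(C)C)c1OCOC.[Li+] | intermediate
18 | 3,5-bis(methoxymethoxy)-4-(3-methylbut-2-en-1-yl)-2-(trimethylsilyl)phenyl trifluoromethanesulfonate | CC(C)=CCc1c(OCOC)cc(OS(=O)(=O)C(F)(F)F)c([Si](C)(C)C)c1OCOC | intermediate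
19 | sodium (1S)-3-[methoxy(methyl)amino]-1-[(2S)-8-(methoxymethoxy)-2-methyl-2-[(1E)-4-methylpenta-1,3-dien-1-yl]-3,4-dihydro-2H-chromen-6-yl]-3-oxopropan-1-olate | CC(C)=C/C=C/[C@]1(C)CCc2cc([C@@H]([O-])CC(=O)N(C)OC)cc(OCOC)c2O1.[Na+] | intermediate
20 | 3,5-bis(methoxymethoxy)-4-(3-methylbut-2-en-1-yl)benzyne (1,2-didehydrobenzene) | CC(C)=CCC1=C(OCOC)C#CC=C1OCOC | intermediate
21 | sodium (2S)-4-[methoxy(methyl)amino]-5,7-bis(methoxymethoxy)-2-[(2S)-8-(methoxymethoxy)-2-methyl-2-[(1E)-4-methylpenta-1,3-dien-1-yl]-3,4-dihydro-2H-chromen-6-yl]-6-(3-methylbut-2-en-1-yl)chroman-4-olate (both C4 epimers) | CC(C)=C/C=C/[C@]1(C)CCc2cc([C@@H]3CC([O-])(N(C)OC)c4c(cc(OCOC)c(CC=C(C)C)c4OCOC)O3)cc(OCOC)c2O1.[Na+] | intermediate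
22 | (2S)-5,7-bis(methoxymethoxy)-2-[(2S)-8-(methoxymethoxy)-2-methyl-2-[(1E)-4-methylpenta-1,3-dien-1-yl]-3,4-dihydro-2H-chromen-6-yl]-6-(3-methylbut-2-en-1-yl)-2,3-dihydro-4H-chromen-4-one | CC(C)=C/C=C/[C@]1(C)CCc2cc([C@@H]3CC(=O)c4c(cc(OCOC)c(CC=C(C)C)c4OCOC)O3)cc(OCOC)c2O1 | intermediate
23 | (2S)-2-[(2S)-2-methyl-2-[(1E)-4-methylpenta-1,3-dien-1-yl]-8-(trimethylsilyloxy)-3,4-dihydro-2H-chromen-6-yl]-6-(3-methylbut-2-en-1-yl)-5,7-bis(trimethylsilyloxy)-2,3-dihydro-4H-chromen-4-one | CC(C)=C/C=C/[C@]1(C)CCc2cc([C@@H]3CC(=O)c4c(cc(O[Si](C)(C)C)c(CC=C(C)C)c4O[Si](C)(C)C)O3)cc(O[Si](C)(C)C)c2O1 | intermediate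
24 | (2S)-5,7-dihydroxy-2-[(2S)-8-hydroxy-2-methyl-2-[(1E)-4-methylpenta-1,3-dien-1-yl]-3,4-dihydro-2H-chromen-6-yl]-6-(3-methylbut-2-en-1-yl)-2,3-dihydro-4H-chromen-4-one | CC(C)=C/C=C/[C@]1(C)CCc2cc([C@@H]3CC(=O)c4c(cc(O)c(CC=C(C)C)c4O)O3)cc(O)c2O1 | target

Total step count: 11. Longest linear sequence: 7 steps (steps 1–5, 10, 11); the ring A branch (steps 6–9) joins at step 10.

Steps most likely to fail

Step 10 (labelled step). The aryl anion may be protonated before it acylates, or may abstract a C3 proton and trigger β-elimination of the aryloxide. Alkoxide addition may also be slow enough for the aryne to be consumed by ene or cycloaddition reactions with the alkenes. The fallback makes the same bond by a Parham cyclisation on a preformed ether, using known chemistry. It sets out from aldehyde 6 and bromophenol 15. The aldol of step 4 is run with the enantiomeric titanium catalyst to give the (R)-silyl ether F1 and, after methanolysis, the (R)-hydroxy ester F2. F2 is converted as in step 5 into the (R)-Weinreb amide F3. Mitsunobu etherification of F3 with 15 (PPh3, diisopropyl azodicarboxylate, toluene, 0 °C) should proceed with inversion to the (S)-aryl ether F4. Bromine–lithium exchange (t-BuLi, THF, −100 °C) then lets the aryllithium at the future C4a attack the amide, and aqueous work-up returns to flavanone 22.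

Step 3. The newly formed conjugated diene may be oxidised further by divalent palladium and benzoquinone, and facial discrimination may be poor on a phenol deactivated by the para-formyl group. The fallback keeps the diene out of the oxidative step and appends it afterwards. It sets out from bromide 2, which is coupled as in step 2 with the 9-BBN adduct of (E)-3-methylpenta-1,3-diene, 9-[(3E)-3-methylpent-3-en-1-yl]-9-borabicyclo[3.3.1]nonane F5, to give the phenol 4-hydroxy-3-(methoxymethoxy)-5-[(3E)-3-methylpent-3-en-1-yl]benzaldehyde F6. The same ligand-controlled oxidative cyclisation, now on the simple alkenylphenol class for which it is established, gives (2S)-2-ethenyl-8-(methoxymethoxy)-2-methylchroman-6-carbaldehyde F7. A Heck reaction of F7 with 1-bromo-2-methylprop-1-ene (Pd(OAc)2, P(o-tol)3, K2CO3, Bu4NCl, DMF, 70 °C) attaches the isobutenyl unit at the vinyl terminus and returns to aldehyde 6.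

Step 11. The tertiary dienyl aryl ether may ionise, the prenyl group may cyclise onto a freed phenol, or ring C may open through the silylated carbonyl group. The fallback introduces the acid-sensitive diene only after deprotection. It sets out from bromide 2 and triflate 18 and returns at the target 24.
- Bromide 2 is taken through the borane F5 and the phenol F6 to the vinylchroman aldehyde F7, as in the fallback for step 3.
- F7 is carried through step 4 to the vinyl silyl ether F8 and the vinyl hydroxy ester F9, and through step 5 to the vinyl Weinreb amide F10.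
- Step 10 on F10 (sodium alkoxide F11, aryne 20 from 18, hemiaminal alkoxide F12) gives the vinyl tris(methoxymethyl) flavanone F13.
- The sturdier 2-vinylchroman should tolerate conventional acetal cleavage (dilute HCl, MeOH, 40 °C), giving the vinyl triphenol F14.
- A Heck reaction of F14 with 1-bromo-2-methylprop-1-ene (Pd(OAc)2, P(o-tol)3, NaOAc, DMF, 70 °C) gives 24.

Further compounds
F1 | step 10 | methyl (3R)-3-[(2S)-8-(methoxymethoxy)-2-methyl-2-[(1E)-4-methylpenta-1,3-dien-1-yl]-3,4-dihydro-2H-chromen-6-yl]-3-(trimethylsilyloxy)propanoate | CC(C)=C/C=C/[C@]1(C)CCc2cc([C@H](O[Si](C)(C)C)CC(=O)OC)cc(OCOC)c2O1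
F2 | step 10 | methyl (3R)-3-hydroxy-3-[(2S)-8-(methoxymethoxy)-2-methyl-2-[(1E)-4-methylpenta-1,3-dien-1-yl]-3,4-dihydro-2H-chromen-6-yl]propanoate | CC(C)=C/C=C/[C@]1(C)CCc2cc([C@H](O)CC(=O)OC)cc(OCOC)c2O1
F3 | step 10 | (3R)-3-hydroxy-N-methoxy-N-methyl-3-[(2S)-8-(methoxymethoxy)-2-methyl-2-[(1E)-4-methylpenta-1,3-dien-1-yl]-3,4-dihydro-2H-chromen-6-yl]propanamide | CC(C)=C/C=C/[C@]1(C)CCc2cc([C@H](O)CC(=O)N(C)OC)cc(OCOC)c2O1
F4 | step 10 | (3S)-3-[2-bromo-3,5-bis(methoxymethoxy)-4-(3-methylbut-2-en-1-yl)phenoxy]-N-methoxy-N-methyl-3-[(2S)-8-(methoxymethoxy)-2-methyl-2-[(1E)-4-methylpenta-1,3-dien-1-yl]-3,4-dihydro-2H-chromen-6-yl]propanamide | CC(C)=C/C=C/[C@]1(C)CCc2cc([C@@H](Oc3cc(OCOC)c(CC=C(C)C)c(OCOC)c3Br)CC(=O)N(C)OC)cc(OCOC)c2O1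
F5 | step 3 | 9-[(3E)-3-methylpent-3-en-1-yl]-9-borabicyclo[3.3.1]nonane | B1(CC/C(C)=C/C)C2CCCC1CCC2
F6 | step 3 | 4-hydroxy-3-(methoxymethoxy)-5-[(3E)-3-methylpent-3-en-1-yl]benzaldehyde | O=Cc1cc(OCOC)c(O)c(CC/C(C)=C/C)c1
F7 | step 3 | (2S)-2-ethenyl-8-(methoxymethoxy)-2-methyl-3,4-dihydro-2H-chromene-6-carbaldehyde | C=C[C@]1(C)CCc2cc(C=O)cc(OCOC)c2O1
F8 | step 11 | methyl (3S)-3-[(2S)-2-ethenyl-8-(methoxymethoxy)-2-methyl-3,4-dihydro-2H-chromen-6-yl]-3-(trimethylsilyloxy)propanoate | C=C[C@]1(C)CCc2cc([C@@H](O[Si](C)(C)C)CC(=O)OC)cc(OCOC)c2O1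
F9 | step 11 | methyl (3S)-3-[(2S)-2-ethenyl-8-(methoxymethoxy)-2-methyl-3,4-dihydro-2H-chromen-6-yl]-3-hydroxypropanoate | C=C[C@]1(C)CCc2cc([C@@H](O)CC(=O)OC)cc(OCOC)c2O1
F10 | step 11 | (3S)-3-[(2S)-2-ethenyl-8-(methoxymethoxy)-2-methyl-3,4-dihydro-2H-chromen-6-yl]-3-hydroxy-N-methoxy-N-methylpropanamide | C=C[C@]1(C)CCc2cc([C@@H](O)CC(=O)N(C)OC)cc(OCOC)c2O1
F11 | step 11 | sodium (1S)-1-[(2S)-2-ethenyl-8-(methoxymethoxy)-2-methyl-3,4-dihydro-2H-chromen-6-yl]-3-[methoxy(methyl)amino]-3-oxopropan-1-olate | C=C[C@]1(C)CCc2cc([C@@H]([O-])CC(=O)N(C)OC)cc(OCOC)c2O1.[Na+]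
F12 | step 11 | sodium (2S)-2-[(2S)-2-ethenyl-8-(methoxymethoxy)-2-methyl-3,4-dihydro-2H-chromen-6-yl]-4-[methoxy(methyl)amino]-5,7-bis(methoxymethoxy)-6-(3-methylbut-2-en-1-yl)chroman-4-olate (both C4 epimers) | C=C[C@]1(C)CCc2cc([C@@H]3CC([O-])(N(C)OC)c4c(cc(OCOC)c(CC=C(C)C)c4OCOC)O3)cc(OCOC)c2O1.[Na+]
F13 | step 11 | (2S)-2-[(2S)-2-ethenyl-8-(methoxymethoxy)-2-methyl-3,4-dihydro-2H-chromen-6-yl]-5,7-bis(methoxymethoxy)-6-(3-methylbut-2-en-1-yl)-2,3-dihydro-4H-chromen-4-one | C=C[C@]1(C)CCc2cc([C@@H]3CC(=O)c4c(cc(OCOC)c(CC=C(C)C)c4OCOC)O3)cc(OCOC)c2O1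
F14 | step 11 | (2S)-2-[(2S)-2-ethenyl-8-hydroxy-2-methyl-3,4-dihydro-2H-chromen-6-yl]-5,7-dihydroxy-6-(3-methylbut-2-en-1-yl)-2,3-dihydro-4H-chromen-4-one | C=C[C@]1(C)CCc2cc([C@@H]3CC(=O)c4c(cc(O)c(CC=C(C)C)c4O)O3)cc(O)c2O1
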